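**Plan**

1. Cuts, in retrosynthetic order: the C16=C17 methylene (Mannich methylenation), C13–C16 (ring D, radical closure), C8–C14 (ring C, palladium allylic alkylation), C13=C14 (cross-metathesis), C9–C11 (conjugate allylation), C8–C15 (acylation), C9–C10 together with O–C7 (radical addition and lactonisation), C4–C18 (enolate methylation), and C4–C5 with C2–C3 (Diels–Alder).
2. Forward order: ring A by Diels–Alder reaction, then the spiro δ-lactone by a titanium-mediated epoxide–acrylate coupling, then ring C in the key step, then ring D by 5-exo radical closure, then the exocyclic methylene and deprotection.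
3. Stereochemistry: C5 comes from an oxazolidinone auxiliary in the Diels–Alder step. C4, C1, C10 and C9 are relayed from C5 (alkylation, hydroboration, radical addition, conjugate allylation). C8 follows from C9 in the key step and C13 from C8 through the bridge.
4. Enabling feature: C8 is shared by the δ-lactone (C10–C20–O–C7–C8–C9) and ring C and lies between the lactone carbonyl C7 and the ketone C15, so it is a soft, doubly stabilised carbanion. Its bond to C14 is axial on the lactone ring and cis to C11, so an allyl unit tethered to C9 can close ring C only in the needed sense.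

Key step: step 20

Remark: atoms carry ent-kaurane numbers throughout (ring A = C1–C5 and C10; C6 on C5; C18 methyl and C19 on C4; C20 on C10; C7 lactone carbonyl; C15 ketone; C16, C17); TBS = tert-butyldimethylsilyl, TBDPS = tert-butyldiphenylsilyl.
Remark: C8 of the β-keto lactones 24, 28 and 31 epimerises and enolises freely and epoxide 19 is used as a mixture of spiro epimers, so these centres carry no descriptor in the SMILES.

**Route**

Step 1
Reactants: 1 glycolaldehyde dimer; 2 1-(triphenylphosphoranylidene)propan-2-one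
Product: 3 (E)-5-hydroxypent-3-en-2-one
Conditions: THF, 65 °C
Reagents that add atoms: none
Why: Wittig olefination of the open-chain aldehyde (in equilibrium with the dimer) by the stabilised ylide should give the E enone, and no stereocentre is formed.

Step 2
Reactants: 3 (E)-5-hydroxypent-3-en-2-one
Product: 4 (E)-5-(tert-butyldiphenylsilyloxy)pent-3-en-2-one
Conditions: TBDPSCl, imidazole, CH2Cl2, 0 °C to rt
Reagents that add atoms: tert-butyl(chloro)diphenylsilane, CC(C)(C)[Si](Cl)(c1ccccc1)c1ccccc1
Why: Standard silylation of the primary allylic alcohol installs the robust group that protects the future C6 oxygen to the last step.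

Step 3
Reactants: 4 (E)-5-(tert-butyldiphenylsilyloxy)pent-3-en-2-one
Product: 5 (E)-2-(tert-butyldimethylsilyloxy)-5-(tert-butyldiphenylsilyloxy)penta-1,3-diene
Conditions: TBSOTf, Et3N, CH2Cl2, 0 °C
Reagents that add atoms: tert-butyldimethylsilyl triflate, CC(C)(C)[Si](C)(C)OS(=O)(=O)C(F)(F)F
Why: Soft enolisation of the methyl ketone should give the cross-conjugated 2-silyloxy diene with the E alkene untouched.

Step 4
Reactants: 6 (S)-4-benzyloxazolidin-2-one; 7 acryloyl chloride
Product: 8 (S)-3-acryloyl-4-benzyloxazolidin-2-one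
Conditions: Et3N, LiCl (cat.), THF, −20 °C to rt
Reagents that add atoms: none
Why: N-acylation of the oxazolidinone under LiCl/amine activation leaves the stereocentre of the auxiliary untouched.

Step 5
Reactants: 5 (E)-2-(tert-butyldimethylsilyloxy)-5-(tert-butyldiphenylsilyloxy)penta-1,3-diene; 8 (S)-3-acryloyl-4-benzyloxazolidin-2-one
Product: 9 (S)-4-benzyl-3-[(1R,2S)-2-(tert-butyldiphenylsilyloxymethyl)-4-(tert-butyldimethylsilyloxy)cyclohex-3-ene-1-carbonyl]oxazolidin-2-one
Conditions: Et2AlCl (1.4 equiv), CH2Cl2, −78 °C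
Reagents that add atoms: none
Why: In this auxiliary-controlled Lewis acid-promoted Diels–Alder reaction the silyloxy group and the terminal alkyl group of the diene both direct C5 to the acyl-bearing carbon C4, the endo transition state places CH2OTBDPS cis to the carbonyl, and the benzyl group of the aluminium chelate shields one acrylamide face so that C5 should form in the needed absolute configuration (C4 is reset in step 7).

Step 6
Reactants: 9 Diels–Alder adduct
Product: 10 methyl (1R,2S)-2-(tert-butyldiphenylsilyloxymethyl)-4-(tert-butyldimethylsilyloxy)cyclohex-3-ene-1-carboxylate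
Conditions: MeOMgBr (from MeMgBr and MeOH), CH2Cl2/MeOH, 0 °C
Reagents that add atoms: bromo(methoxy)magnesium, CO[Mg]Br
Why: Transesterification at the exocyclic imide carbonyl releases the auxiliary under mild conditions that the silyl enol ether should tolerate, and no stereocentre changes.

Step 7
Reactants: 10 methyl ester
Product: 12 methyl (1R,2S)-2-(tert-butyldiphenylsilyloxymethyl)-1-methyl-4-(tert-butyldimethylsilyloxy)cyclohex-3-ene-1-carboxylate, via lithium ester enolate 11 (not isolated)
Conditions: LiN(iPr)2, THF, −78 °C; then MeI, DMPU, −78 to −20 °C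
Reagents that add atoms: iodomethane, CI
Why: In this ester enolate alkylation the CH2OTBDPS group on C5 blocks its own face, so methyl iodide should enter trans to it and set quaternary C4 with the ester carbon C19 cis to C6.

Step 8
Reactants: 12 quaternary methyl ester
Product: 13 [(1R,2S)-2-(tert-butyldiphenylsilyloxymethyl)-1-methyl-4-(tert-butyldimethylsilyloxy)cyclohex-3-en-1-yl]methanol
Conditions: LiAlH4, Et2O, 0 °C
Reagents that add atoms: none
Why: Hydride reduction of the neopentyl ester gives the C19 alcohol, and the silyl ethers and the silyl enol ether are inert to the reagent.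

Step 9
Reactants: 13 C19 alcohol
Product: 14 (1R,2S)-1-(tert-butyldimethylsilyloxymethyl)-2-(tert-butyldiphenylsilyloxymethyl)-1-methyl-4-(tert-butyldimethylsilyloxy)cyclohex-3-ene
Conditions: TBSCl, imidazole, DMF, rt
Reagents that add atoms: tert-butyl(chloro)dimethylsilane, CC(C)(C)[Si](C)(C)Cl
Why: Silylation gives C19 a base-stable group that can later be removed together with the C1 silyl ether and apart from the TBDPS ether.

Step 10
Reactants: 14 tris-silyl cyclohexene
Product: 16 2-(tert-butyldimethylsilyloxy)-5-(tert-butyldimethylsilyloxymethyl)-6-(tert-butyldiphenylsilyloxymethyl)-5-methylcyclohexan-1-ol (C10 hydroxyl trans to both neighbours; C1 silyloxy cis to C6), via monoalkylborane 15 (not isolated)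
Conditions: BH3·THF, THF, 0 °C to rt; then NaOH, H2O2, 0 °C
Reagents that add atoms: hydrogen peroxide, OO
Why: In the hydroboration–oxidation of the silyl enol ether boron adds to C10 and hydrogen to C1, syn and from the face away from C6 and the C19 arm, which leaves the C1 silyloxy group cis to C6 (the C10 carbinol centre is removed in step 11).

Step 11
Reactants: 16 ring A alcohol
Product: 17 (2S,5R,6S)-2-(tert-butyldimethylsilyloxy)-5-(tert-butyldimethylsilyloxymethyl)-6-(tert-butyldiphenylsilyloxymethyl)-5-methylcyclohexan-1-one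
Conditions: Dess–Martin periodinane, CH2Cl2, 0 °C to rt
Reagents that add atoms: none
Why: Dess–Martin oxidation is non-basic, so the β-silyloxy ketone should neither epimerise at C5 nor eliminate.

Step 12
Reactants: 17 ring A ketone
Product: 18 the corresponding 1-methylidenecyclohexane (exocyclic alkene C10=C20)
Conditions: Cp2TiMe2, toluene, 70 °C
Reagents that add atoms: dimethyltitanocene, C[Ti](C)(C1C=CC=C1)C1C=CC=C1
Why: Petasis methylenation by the non-basic titanium carbene converts the hindered, base-sensitive ketone into the exocyclic alkene without touching C1 or C5.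

Step 13
Reactants: 18 exocyclic alkene
Product: 19 the spiro-epoxide across C10–C20 (1-oxaspiro[2.5]octane; both spiro epimers)
Conditions: dimethyldioxirane, acetone, 0 °C
Reagents that add atoms: dimethyldioxirane, CC1(C)OO1
Why: Neutral oxygen transfer to the 1,1-disubstituted alkene gives the epoxide, and either spiro epimer serves because C10 becomes a planar radical in step 14.

Step 14
Reactants: 19 spiro-epoxide; 20 2,2,2-trifluoroethyl acrylate
Product: 21 the 7,20-spirolactone (2-oxaspiro[5.5]undecan-3-one) carrying 1-OTBS 19-OTBS and 6-OTBDPS groups with C20 cis to C6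
Conditions: Cp2TiCl2 (20 mol %), Zn, 2,4,6-collidine·HCl, THF, rt
Reagents that add atoms: none
Why: Reductive epoxide opening by Cp2TiCl (trivalent titanium, Nugent–RajanBabu conditions) gives the tertiary C10 radical, whose Giese addition to the acrylate should occur opposite the axial C19 arm and the C6 and O1 substituents and so set quaternary C10 with C9 trans to C6, after which the C20 titanium alkoxide lactonises onto the trifluoroethyl ester.

Step 15
Reactants: 21 spirolactone
Product: 24 the 8-acetyl spirolactone (C8 epimers and enol), via lithium lactone enolate 22 (not isolated), via chelated lithium hemiaminal 23 (not isolated)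
Conditions: LiN(iPr)2, THF, −78 °C; then MeC(O)N(OMe)Me, −78 to 0 °C; aq NH4Cl
Reagents that add atoms: N-methoxy-N-methylacetamide, CC(=O)N(C)OC
Why: Claisen-type C-acylation of the lactone enolate by the Weinreb amide stops at the chelated adduct, which releases the ketone only on work-up.

Step 16
Reactants: 24 8-acetyl spirolactone
Product: 27 the 8-acetyl-8,9-didehydro spirolactone (alkylidene β-keto lactone), via α-phenylselanyl keto lactone 25 (not isolated), via selenoxide 26 (not isolated)
Conditions: PhSeCl, pyridine, CH2Cl2, 0 °C; then H2O2 (30 % aq), 0 °C to rt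
Reagents that add atoms: none
Why: Selenenylation of the β-dicarbonyl carbon followed by oxidation and selenoxide syn-elimination can take only a C9 hydrogen and so gives the C8=C9 alkene.

Step 17
Reactants: 27 alkylidene β-keto lactone
Product: 28 the 9-allyl-8-acetyl spirolactone with C11 cis to C1 on the lactone ring (C8 epimers)
Conditions: allyltrimethylsilane, TiCl4, CH2Cl2, −78 °C
Reagents that add atoms: allyltrimethylsilane, C=CC[Si](C)(C)C
Why: In this Hosomi–Sakurai conjugate allylation of the TiCl4-chelated alkylidene β-dicarbonyl the silane should approach C9 from the side of C1, whose equatorial silyloxy group can turn away, and not past the C6 arm that quaternary C4 holds over the other face, which sets C9.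

Step 18
Reactants: 29 (Z)-but-2-ene-1,4-diol
Product: 30 (Z)-but-2-ene-1,4-diyl dimethyl dicarbonate
Conditions: ClCO2Me, pyridine, CH2Cl2, 0 °C
Reagents that add atoms: methyl chloroformate, COC(=O)Cl
Why: Acylation of both hydroxyl groups gives the symmetrical metathesis partner that carries the carbonate leaving group.

Step 19
Reactants: 28 9-allyl-8-acetyl spirolactone; 30 (Z)-but-2-ene-1,4-diyl dimethyl dicarbonate (excess)
Product: 31 the 8-acetyl spirolactone with an (E)-4-(methoxycarbonyloxy)but-2-enyl chain on C9 (C8 epimers)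
Conditions: second-generation Grubbs catalyst (5 mol %), CH2Cl2, 40 °C
Reagents that add atoms: none
Why: Olefin cross-metathesis of the terminal alkene with the dicarbonate adds C14 and the leaving group, and the E/Z composition matters little because both isomers ionise to the same allyl system.

Step 20
Reactants: 31 allylic carbonate
Product: 32 the cis-fused cyclohexene spirolactone (C12=C13) with quaternary C8 bearing the acetyl group
Conditions: Pd(PPh3)4 (10 mol %), THF, 65 °C
Reagents that add atoms: none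
Why: Zerovalent palladium ionises the allylic methyl carbonate with loss of CO2 to a π-allyl complex spanning C12–C14, and the methoxide released deprotonates C8, whose anion is stabilised by the lactone carbonyl C7 and the ketone C15, so no external base is needed. The closest known reaction type is the intramolecular Tsuji–Trost alkylation of β-keto esters with allylic carbonates, here in its endo mode. Ring C closes by bond formation between C8 and the distal allyl terminus C14 (six-membered, endo with respect to the allyl unit, leaving the cis C12=C13 alkene in the ring), which needs the anti allyl complex reached by η3–η1–η3 isomerisation of the syn complex formed first from the E carbonate. The new quaternary stereocentre C8 is controlled by C9: the tether C11–C13 can bring C14 only to the enolate face on which C11 stands and perpendicular to the enolate plane, so the C8–C14 bond should be axial on the lactone ring and cis to C11, with the acetyl group on the other face. The step needs C- over O-alkylation and six- over four-membered closure; attack at C12 would give a strained vinylcyclobutane, and an O-allylated enol ether would be re-ionised by the catalyst, so the system should funnel to the C-alkylated cyclohexene.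

Step 21
Reactants: 32 cyclohexene spirolactone
Product: 33 the 1,19-diol (TBDPS ether at C6 retained)
Conditions: CSA (0.3 equiv), MeOH/CH2Cl2 1:1, rt
Reagents that add atoms: none
Why: Acid-catalysed methanolysis should remove the two TBS ethers and leave the far more acid-stable TBDPS ether, while the lactone carbonyl on quaternary C8 is too hindered to transesterify.

Step 22
Reactants: 33 1,19-diol
Product: 34 the 1,19-diacetate
Conditions: Ac2O, pyridine, DMAP, CH2Cl2, rt
Reagents that add atoms: acetic anhydride, CC(=O)OC(C)=O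
Why: DMAP-catalysed acetylation installs the two acetates of the target now that no strongly basic step remains.

Step 23
Reactants: 34 1,19-diacetate
Product: 36 the C16 iodo ketone, via trimethylsilyl enol ether 35 (not isolated)
Conditions: TMSOTf, Et3N, CH2Cl2, 0 °C; then NIS, THF, 0 °C
Reagents that add atoms: N-iodosuccinimide, O=C1CCC(=O)N1I
Why: Soft enolisation of the methyl ketone (its only enolisable position) and electrophilic iodination of the silyl enol ether give the α-iodo ketone without touching the ring alkene or the acetates.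

Step 24
Reactants: 36 iodo ketone
Product: 37 the tetracyclic bicyclo[3.2.1]octan-15-one (rings C and D) with the 6-OTBDPS group
Conditions: Bu3SnH (slow addition), AIBN, benzene (high dilution), 80 °C
Reagents that add atoms: none
Why: In this tin hydride radical cyclisation the C16 α-keto radical should close 5-exo-trig onto C13, which the pseudoaxial acyl arm on C8 can reach, and because the two-atom bridge can only span one face of ring C the new centre C13 is set by C8 before the C12 radical is reduced.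

Step 25
Reactants: 37 tetracyclic ketone
Product: 38 the 16-methylene-15-ketone (TBDPS ether of the target)
Conditions: (CH2O)n, PhNHMe·CF3CO2H, THF, 65 °C
Reagents that add atoms: formaldehyde (as paraformaldehyde), C=O
Why: Mannich-type α-methylenation (condensation with the iminium ion, then loss of the amine) takes place at C16, the only enolisable position of the ketone.

Step 26
Reactants: 38 TBDPS ether of the target
Product: 39 CNP0105570.2
Conditions: HF·pyridine, pyridine, THF, 0 °C to rt
Reagents that add atoms: none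
Why: Buffered fluoride cleavage of the silyl ether frees the C6 hydroxyl under conditions that should neither move an acetyl group nor add to the enone.

**Compound list**

1 | glycolaldehyde dimer (1,4-dioxane-2,5-diol) | OC1COC(O)CO1 | starting material
2 | 1-(triphenylphosphoranylidene)propan-2-one | CC(=O)C=P(c1ccccc1)(c1ccccc1)c1ccccc1 | starting material
3 | (E)-5-hydroxypent-3-en-2-one | CC(=O)/C=C/CO | intermediate
4 | (E)-5-(tert-butyldiphenylsilyloxy)pent-3-en-2-one | CC(=O)/C=C/CO[Si](c1ccccc1)(c1ccccc1)C(C)(C)C | intermediate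
5 | (E)-2-(tert-butyldimethylsilyloxy)-5-(tert-butyldiphenylsilyloxy)penta-1,3-diene | C=C(O[Si](C)(C)C(C)(C)C)/C=C/CO[Si](c1ccccc1)(c1ccccc1)C(C)(C)C | intermediate
6 | (S)-4-benzyloxazolidin-2-one | O=C1N[C@@H](Cc2ccccc2)CO1 | starting material
7 | acryloyl chloride | C=CC(=O)Cl | starting material
8 | (S)-3-acryloyl-4-benzyloxazolidin-2-one | C=CC(=O)N1[C@@H](Cc2ccccc2)COC1=O | intermediate
9 | Diels–Alder adduct, (S)-4-benzyl-3-[(1R,2S)-2-(TBDPS-oxymethyl)-4-(TBS-oxy)cyclohex-3-ene-1-carbonyl]oxazolidin-2-one | O=C(N1[C@@H](Cc2ccccc2)COC1=O)[C@@H]1CCC(O[Si](C)(C)C(C)(C)C)=C[C@@H]1CO[Si](c1ccccc1)(c1ccccc1)C(C)(C)C | intermediate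
10 | methyl (1R,2S)-2-(TBDPS-oxymethyl)-4-(TBS-oxy)cyclohex-3-ene-1-carboxylate | COC(=O)[C@@H]1CCC(O[Si](C)(C)C(C)(C)C)=C[C@@H]1CO[Si](c1ccccc1)(c1ccccc1)C(C)(C)C | intermediate
11 | lithium enolate of ester 10 | [Li]OC(OC)=C1CCC(O[Si](C)(C)C(C)(C)C)=C[C@@H]1CO[Si](c1ccccc1)(c1ccccc1)C(C)(C)C | intermediate
12 | methyl (1R,2S)-2-(TBDPS-oxymethyl)-1-methyl-4-(TBS-oxy)cyclohex-3-ene-1-carboxylate | COC(=O)[C@]1(C)CCC(O[Si](C)(C)C(C)(C)C)=C[C@@H]1CO[Si](c1ccccc1)(c1ccccc1)C(C)(C)C | intermediate
13 | [(1R,2S)-2-(TBDPS-oxymethyl)-1-methyl-4-(TBS-oxy)cyclohex-3-en-1-yl]methanol | OC[C@]1(C)CCC(O[Si](C)(C)C(C)(C)C)=C[C@@H]1CO[Si](c1ccccc1)(c1ccccc1)C(C)(C)C | intermediate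
14 | (1R,2S)-1-(TBS-oxymethyl)-2-(TBDPS-oxymethyl)-1-methyl-4-(TBS-oxy)cyclohex-3-ene | CC(C)(C)[Si](C)(C)OC[C@]1(C)CCC(O[Si](C)(C)C(C)(C)C)=C[C@@H]1CO[Si](c1ccccc1)(c1ccccc1)C(C)(C)C | intermediate
15 | C10 monoalkylborane from 14 (boron trans to C6 and to the C1 silyloxy group) | CC(C)(C)[Si](C)(C)OC[C@]1(C)CC[C@H](O[Si](C)(C)C(C)(C)C)[C@@H](B)[C@@H]1CO[Si](c1ccccc1)(c1ccccc1)C(C)(C)C | intermediate
16 | ring A alcohol, 2-(TBS-oxy)-5-(TBS-oxymethyl)-6-(TBDPS-oxymethyl)-5-methylcyclohexan-1-ol (hydroxyl trans to both neighbours) | CC(C)(C)[Si](C)(C)OC[C@]1(C)CC[C@H](O[Si](C)(C)C(C)(C)C)[C@@H](O)[C@@H]1CO[Si](c1ccccc1)(c1ccccc1)C(C)(C)C | intermediate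
17 | (2S,5R,6S)-2-(TBS-oxy)-5-(TBS-oxymethyl)-6-(TBDPS-oxymethyl)-5-methylcyclohexan-1-one | CC(C)(C)[Si](C)(C)OC[C@]1(C)CC[C@H](O[Si](C)(C)C(C)(C)C)C(=O)[C@@H]1CO[Si](c1ccccc1)(c1ccccc1)C(C)(C)C | intermediate
18 | methylidene analogue of 17 (C10=C20) | CC(C)(C)[Si](C)(C)OC[C@]1(C)CC[C@H](O[Si](C)(C)C(C)(C)C)C(=C)[C@@H]1CO[Si](c1ccccc1)(c1ccccc1)C(C)(C)C | intermediate
19 | C10–C20 spiro-epoxide (spiro epimers) | CC(C)(C)[Si](C)(C)OC[C@]1(C)CC[C@H](O[Si](C)(C)C(C)(C)C)C2(CO2)[C@@H]1CO[Si](c1ccccc1)(c1ccccc1)C(C)(C)C | intermediate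
20 | 2,2,2-trifluoroethyl acrylate | C=CC(=O)OCC(F)(F)F | starting material
21 | 7,20-spirolactone with 1-OTBS, 19-OTBS and 6-OTBDPS (C20 cis to C6, C19 and O1) | O=C1CC[C@]2(CO1)[C@@H](O[Si](C)(C)C(C)(C)C)CC[C@@](C)(CO[Si](C)(C)C(C)(C)C)[C@H]2CO[Si](c1ccccc1)(c1ccccc1)C(C)(C)C | intermediate
22 | lithium enolate of lactone 21 | [Li]OC1=CC[C@]2(CO1)[C@@H](O[Si](C)(C)C(C)(C)C)CC[C@@](C)(CO[Si](C)(C)C(C)(C)C)[C@H]2CO[Si](c1ccccc1)(c1ccccc1)C(C)(C)C | intermediate
23 | lithium hemiaminal from 22 and the Weinreb amide | CON(C)C(C)(O[Li])C1C[C@]2(COC1=O)[C@@H](O[Si](C)(C)C(C)(C)C)CC[C@@](C)(CO[Si](C)(C)C(C)(C)C)[C@H]2CO[Si](c1ccccc1)(c1ccccc1)C(C)(C)C | intermediate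
24 | 8-acetyl spirolactone (C8 epimers) | CC(=O)C1C[C@]2(COC1=O)[C@@H](O[Si](C)(C)C(C)(C)C)CC[C@@](C)(CO[Si](C)(C)C(C)(C)C)[C@H]2CO[Si](c1ccccc1)(c1ccccc1)C(C)(C)C | intermediate
25 | 8-acetyl-8-phenylselanyl spirolactone | CC(=O)C1([Se]c3ccccc3)C[C@]2(COC1=O)[C@@H](O[Si](C)(C)C(C)(C)C)CC[C@@](C)(CO[Si](C)(C)C(C)(C)C)[C@H]2CO[Si](c1ccccc1)(c1ccccc1)C(C)(C)C | intermediate
26 | selenoxide of 25 | CC(=O)C1([Se](=O)c3ccccc3)C[C@]2(COC1=O)[C@@H](O[Si](C)(C)C(C)(C)C)CC[C@@](C)(CO[Si](C)(C)C(C)(C)C)[C@H]2CO[Si](c1ccccc1)(c1ccccc1)C(C)(C)C | intermediate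
27 | 8-acetyl-8,9-didehydro spirolactone | CC(=O)C1=C[C@]2(COC1=O)[C@@H](O[Si](C)(C)C(C)(C)C)CC[C@@](C)(CO[Si](C)(C)C(C)(C)C)[C@H]2CO[Si](c1ccccc1)(c1ccccc1)C(C)(C)C | intermediate
28 | 9-allyl-8-acetyl spirolactone (C11 cis to C1 on the lactone ring; C8 epimers) | CC(=O)C1[C@@H](CC=C)[C@]2(COC1=O)[C@@H](O[Si](C)(C)C(C)(C)C)CC[C@@](C)(CO[Si](C)(C)C(C)(C)C)[C@H]2CO[Si](c1ccccc1)(c1ccccc1)C(C)(C)C | intermediate
29 | (Z)-but-2-ene-1,4-diol | OC/C=C\CO | starting material
30 | (Z)-but-2-ene-1,4-diyl dimethyl dicarbonate | COC(=O)OC/C=C\COC(=O)OC | intermediate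
31 | key-step precursor, 8-acetyl spirolactone with (E)-4-(methoxycarbonyloxy)but-2-enyl on C9 (C8 epimers) | CC(=O)C1[C@@H](C/C=C/COC(=O)OC)[C@]2(COC1=O)[C@@H](O[Si](C)(C)C(C)(C)C)CC[C@@](C)(CO[Si](C)(C)C(C)(C)C)[C@H]2CO[Si](c1ccccc1)(c1ccccc1)C(C)(C)C | intermediate
32 | key-step product, cis-fused cyclohexene spirolactone with quaternary C8 (acetyl) | CC(=O)[C@]23CC=CC[C@H]2[C@]1(COC3=O)[C@@H](O[Si](C)(C)C(C)(C)C)CC[C@@](C)(CO[Si](C)(C)C(C)(C)C)[C@H]1CO[Si](c1ccccc1)(c1ccccc1)C(C)(C)C | intermediate
33 | 1,19-diol of 32 | CC(=O)[C@]23CC=CC[C@H]2[C@]1(COC3=O)[C@@H](O)CC[C@@](C)(CO)[C@H]1CO[Si](c1ccccc1)(c1ccccc1)C(C)(C)C | intermediate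
34 | 1,19-diacetate | CC(=O)[C@]23CC=CC[C@H]2[C@]1(COC3=O)[C@@H](OC(C)=O)CC[C@@](C)(COC(C)=O)[C@H]1CO[Si](c1ccccc1)(c1ccccc1)C(C)(C)C | intermediate
35 | trimethylsilyl enol ether of 34 (C15=C16) | C=C(O[Si](C)(C)C)[C@]23CC=CC[C@H]2[C@]1(COC3=O)[C@@H](OC(C)=O)CC[C@@](C)(COC(C)=O)[C@H]1CO[Si](c1ccccc1)(c1ccccc1)C(C)(C)C | intermediate
36 | C16 iodo ketone | ICC(=O)[C@]23CC=CC[C@H]2[C@]1(COC3=O)[C@@H](OC(C)=O)CC[C@@](C)(COC(C)=O)[C@H]1CO[Si](c1ccccc1)(c1ccccc1)C(C)(C)C | intermediate
37 | tetracyclic 15-ketone (bicyclo[3.2.1]octanone), 6-OTBDPS | C1C(=O)[C@]23C[C@H]1CC[C@H]2[C@]1(COC3=O)[C@@H](OC(C)=O)CC[C@@](C)(COC(C)=O)[C@H]1CO[Si](c1ccccc1)(c1ccccc1)C(C)(C)C | intermediate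
38 | 16-methylene-15-ketone, 6-OTBDPS | C=C1C(=O)[C@]23C[C@H]1CC[C@H]2[C@]1(COC3=O)[C@@H](OC(C)=O)CC[C@@](C)(COC(C)=O)[C@H]1CO[Si](c1ccccc1)(c1ccccc1)C(C)(C)C | intermediate
39 | CNP0105570.2 (1S,4R,5R,8S,9S,10S,13R in the numbering used here) | C=C1C(=O)[C@]23C[C@H]1CC[C@H]2[C@]1(COC3=O)[C@@H](OC(C)=O)CC[C@@](C)(COC(C)=O)[C@H]1CO | target

**Step count and risks**

Total: 26 steps. Longest linear sequence: 24 steps (steps 1–3, 5–17 and 19–26).

Step 17 is the most exposed: facial selectivity in the addition to C9 may be poor or reversed, because the C1 and C5 arms of ring A shield the two faces of the alkylidene to a similar degree. The fallback sets out from 27 and returns at 28. If the silane enters mainly from the C5 side, the product is the C9 epimer of the allyl β-keto lactone F1. This is selenenylated as in step 16 to the 8-phenylselanyl compound F2, oxidised to the selenoxide F3, and eliminated to the tetrasubstituted 9-allyl alkylidene β-keto lactone F4. C9 is then set by conjugate reduction with Hantzsch ester (toluene, 60 °C): hydride takes the face the carbon nucleophile preferred, which leaves C11 on the C1 side and gives 28.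

Step 20 may fail through ionisation without productive closure: slow syn-to-anti isomerisation of the allyl unit, O-alkylation to a vinyl dihydropyran that is not returned, or β-hydride loss to a diene. The fallback sets out from 21 and returns at 32. The lactone enolate (LiN(iPr)2) is selenenylated with PhSeBr to the 8-phenylselanyl spirolactone F5, oxidised (H2O2) to the selenoxide F6 and eliminated to the 8,9-unsaturated spirolactone F7. Copper-catalysed conjugate addition of CH2=CHCH2MgBr (CuBr·SMe2) to C9, with trapping of the enolate by allyl bromide, gives the trans-8,9-diallyl lactone F8. Ring-closing metathesis with the second-generation Grubbs catalyst closes ring C as the cyclohexene lactone F9. Its enolate (LiN(iPr)2) adds to acetaldehyde on the convex face, syn to H9, to give the cis-fused 8-(1-hydroxyethyl) lactone F10, and Dess–Martin oxidation gives 32. Here C8–C14 is made by enolate allylation and ring C by metathesis.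

Step 24 may fail through competing closure onto C12 (a bicyclo[2.2.2]octane) or through reduction of the α-keto radical before it cyclises. The fallback sets out from 34 and returns at 37. The silyl enol ether 35 is isolated (TMSOTf, Et3N) and cyclised by Saegusa-type oxidative cycloalkenylation (Pd(OAc)2 cat., O2, DMSO; divalent palladium). The palladium enolate adds across C12=C13 in the 5-exo sense and β-hydride elimination gives the 11,12-unsaturated bicyclo[3.2.1]octanone F11. Hydrogenation (H2, Pd/C, EtOAc) then gives 37.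

**Further compounds**

F1 | step 17 | C9 epimer of allyl β-keto lactone 28 | CC(=O)C1[C@H](CC=C)[C@]2(COC1=O)[C@@H](O[Si](C)(C)C(C)(C)C)CC[C@@](C)(CO[Si](C)(C)C(C)(C)C)[C@H]2CO[Si](c1ccccc1)(c1ccccc1)C(C)(C)C
F2 | step 17 | 8-phenylselanyl derivative of F1 | CC(=O)C1([Se]c3ccccc3)[C@H](CC=C)[C@]2(COC1=O)[C@@H](O[Si](C)(C)C(C)(C)C)CC[C@@](C)(CO[Si](C)(C)C(C)(C)C)[C@H]2CO[Si](c1ccccc1)(c1ccccc1)C(C)(C)C
F3 | step 17 | selenoxide of F2 | CC(=O)C1([Se](=O)c3ccccc3)[C@H](CC=C)[C@]2(COC1=O)[C@@H](O[Si](C)(C)C(C)(C)C)CC[C@@](C)(CO[Si](C)(C)C(C)(C)C)[C@H]2CO[Si](c1ccccc1)(c1ccccc1)C(C)(C)C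
F4 | step 17 | 9-allyl-8-acetyl-8,9-didehydro spirolactone | CC(=O)C1=C(CC=C)[C@]2(COC1=O)[C@@H](O[Si](C)(C)C(C)(C)C)CC[C@@](C)(CO[Si](C)(C)C(C)(C)C)[C@H]2CO[Si](c1ccccc1)(c1ccccc1)C(C)(C)C
F5 | step 20 | 8-phenylselanyl spirolactone | O=C1C([Se]c3ccccc3)C[C@]2(CO1)[C@@H](O[Si](C)(C)C(C)(C)C)CC[C@@](C)(CO[Si](C)(C)C(C)(C)C)[C@H]2CO[Si](c1ccccc1)(c1ccccc1)C(C)(C)C
F6 | step 20 | selenoxide of F5 | O=C1C([Se](=O)c3ccccc3)C[C@]2(CO1)[C@@H](O[Si](C)(C)C(C)(C)C)CC[C@@](C)(CO[Si](C)(C)C(C)(C)C)[C@H]2CO[Si](c1ccccc1)(c1ccccc1)C(C)(C)C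
F7 | step 20 | 8,9-didehydro spirolactone | O=C1C=C[C@]2(CO1)[C@@H](O[Si](C)(C)C(C)(C)C)CC[C@@](C)(CO[Si](C)(C)C(C)(C)C)[C@H]2CO[Si](c1ccccc1)(c1ccccc1)C(C)(C)C
F8 | step 20 | trans-8,9-diallyl spirolactone | O=C1[C@H](CC=C)[C@@H](CC=C)[C@]2(CO1)[C@@H](O[Si](C)(C)C(C)(C)C)CC[C@@](C)(CO[Si](C)(C)C(C)(C)C)[C@H]2CO[Si](c1ccccc1)(c1ccccc1)C(C)(C)C
F9 | step 20 | ring C cyclohexene lactone without the acetyl group (C8 epimers) | C12CC=CC[C@H]1[C@]3(COC2=O)[C@@H](O[Si](C)(C)C(C)(C)C)CC[C@@](C)(CO[Si](C)(C)C(C)(C)C)[C@H]3CO[Si](c1ccccc1)(c1ccccc1)C(C)(C)C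
F10 | step 20 | cis-fused 8-(1-hydroxyethyl) lactone (carbinol epimers) | CC(O)[C@]23CC=CC[C@H]2[C@]1(COC3=O)[C@@H](O[Si](C)(C)C(C)(C)C)CC[C@@](C)(CO[Si](C)(C)C(C)(C)C)[C@H]1CO[Si](c1ccccc1)(c1ccccc1)C(C)(C)C
F11 | step 24 | 11,12-didehydro bicyclo[3.2.1]octan-15-one | C1C(=O)[C@]23C[C@H]1C=C[C@H]2[C@]1(COC3=O)[C@@H](OC(C)=O)CC[C@@](C)(COC(C)=O)[C@H]1CO[Si](c1ccccc1)(c1ccccc1)C(C)(C)C
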